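**Retrosynthesis (ring-forming order)**
- The 22-membered cyclophane is closed last, at the aryl–CH(OH) bond, by a catalytic enantioselective intramolecular Ni/Cr Nozaki–Hiyama–Kishi (NHK) coupling of an aryl iodide with an aliphatic aldehyde. This step sets the (R)-carbinol (Step 8, proposed new method).
- The (E)-olefin comes from cross-metathesis of a terminal alkene on the diaryl ether with 8-nonenal (Step 7).
- The hindered diaryl ether (acyclic C–O bond) comes from Chan–Lam coupling of an arylboronic acid with 4-iodosyringol (Step 5).
- Ring A comes from 3,5-dibromoanisole via B-alkyl Suzuki coupling; ring B comes from syringol. Both aromatic rings are commercial, so the macrocycle is the only ring formed. A global aryl-OMe cleavage finishes the synthesis.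

**Assumptions**
- The target carbinol is (R) by CIP (O > Ar > CH2 > H), obtained by Si-face aryl delivery to the aldehyde.
- The ligand enantiomer for Step 8 is matched empirically; (S)-L* is assumed to give (R).
- 8-Nonenal is made from commercial 8-nonen-1-ol.

## Route

**Step 1**
Reactants: 1 (1,6-heptadiene)
Product: 2 (B-(hept-6-en-1-yl)-9-BBN)
Conditions: 9-BBN (1.0 equiv; diene 3 equiv), THF, 0 °C → rt, 4 h
Reagents that add atoms: 9-BBN, B1C2CCCC1CCC2
Why: Hydroboration (anti-Markovnikov) with 9-BBN is selective for one terminal alkene, and excess diene suppresses bis-hydroboration.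

**Step 2**
Reactants: 3 (3,5-dibromoanisole, 2 equiv) + 2
Product: 4 (1-bromo-3-(hept-6-en-1-yl)-5-methoxybenzene)
Conditions: Pd(dppf)Cl2 (5 mol%), K3PO4, THF/H2O 10:1, 60 °C, 12 h
Reagents that add atoms: none
Why: B-alkyl Suzuki–Miyaura coupling (sp3–sp2); excess dibromide favours mono-alkylation, and the terminal alkene is inert.

**Step 3**
Reactants: 4
Product: 5 (3-(hept-6-en-1-yl)-5-methoxyphenylboronic acid)
Conditions: n-BuLi, THF, −78 °C; B(OiPr)3, −78 °C → rt; 1 M HCl
Reagents that add atoms: triisopropyl borate, CC(C)OB(OC(C)C)OC(C)C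
Why: Br/Li exchange followed by borylation (Miyaura-type lithiation–borylation) is compatible with the alkene and the OMe group.

**Step 4**
Reactants: 6 (2,6-dimethoxyphenol)
Product: 7 (4-iodo-2,6-dimethoxyphenol)
Conditions: NIS (1.05 equiv), MeCN, 0 °C → rt, 2 h
Reagents that add atoms: N-iodosuccinimide, O=C1CCC(=O)N1I
Why: Electrophilic aromatic iodination goes para to the free OH, the only open activated position.

**Step 5**
Reactants: 5 (1.5 equiv) + 7
Product: 8 (2-(3-(hept-6-en-1-yl)-5-methoxyphenoxy)-5-iodo-1,3-dimethoxybenzene)
Conditions: Cu(OAc)2 (1.5 equiv), pyridine, 4 Å MS, CH2Cl2, air, rt, 48 h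
Reagents that add atoms: none
Why: Chan–Lam O-arylation joins the phenol and the boronic acid and leaves the aryl iodide and alkene untouched.

**Step 6**
Reactants: 9 (8-nonen-1-ol)
Product: 10 (8-nonenal)
Conditions: Dess–Martin periodinane (1.3 equiv), NaHCO3, CH2Cl2, 0 °C → rt, 1 h
Reagents that add atoms: none
Why: Mild alcohol-to-aldehyde oxidation that leaves the alkene intact.

**Step 7**
Reactants: 8 + 10 (3 equiv)
Product: 11 ((E)-aldehyde–aryl iodide seco precursor)
Conditions: Hoveyda–Grubbs II (5 mol%), CH2Cl2 (0.05 M), 40 °C, 16 h, N2 sweep; E-isomer isolated on AgNO3–SiO2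
Reagents that add atoms: none
Why: Olefin cross-metathesis between two type-I terminal alkenes; excess aldehyde partner limits homodimer of 8, and the thermodynamic E product is enriched and purified by Ag-silica chromatography.

**Step 8**
Reactants: 11
Product: 12 ((R,E)-macrocyclic trimethyl ether)
Conditions: Substrate added by syringe pump over 12 h (final ~2 mM) to CrCl3 (20 mol%), (S)-L* (24 mol%), NiCl2·DME (10 mol%), Mn (5 equiv), Cp2ZrCl2 (20 mol%), TMSCl (3 equiv), THF/DMF 4:1, rt; then 1 M HCl, THF, 10 min. (S)-L* is a chiral bidentate sulfonamide–oxazoline ligand.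
Reagents that add atoms: none (the TMS ether formed in situ is cleaved on workup)
Why: Intramolecular NHK coupling closes the ring chemoselectively at the aryl iodide and the aldehyde, and the Cr–(S)-L* aryl species adds to the Si face to give the (R)-carbinol.
Proposed new method: catalytic enantioselective macrocyclization by Ni/Cr arylation of an aliphatic aldehyde. Ni(0) inserts into Ar–I, Ar transmetalates to chiral Cr(III), and the aryl-Cr adds to the aldehyde through a Cr-bound alkoxide transition state; Mn/TMSCl turns the Cr over, and slow addition gives pseudo-high dilution. The closest known reactions are racemic aryl-halide NHK couplings, intramolecular NHK macrocyclizations, and asymmetric Cr–sulfonamide NHK of vinyl and allyl halides.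

**Step 9**
Reactants: 12
Product: 13 (target)
Conditions: NaSEt (12 equiv), DMF, 140 °C, 4 h; then 1 M HCl
Reagents that add atoms: none (the methyl groups leave as MeSEt)
Why: SN2 thiolate O-demethylation cleaves all three aryl methyl ethers without touching the E-alkene or the benzylic alkoxide, and the carbinol cannot ionize because no ortho/para phenoxide is conjugated to it.

## Compound list
1 | 1,6-heptadiene | C=CCCCC=C | starting material
2 | B-(hept-6-en-1-yl)-9-borabicyclo[3.3.1]nonane | C=CCCCCCB1C2CCCC1CCC2 | intermediate
3 | 3,5-dibromoanisole | COc1cc(Br)cc(Br)c1 | starting material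
4 | 1-bromo-3-(hept-6-en-1-yl)-5-methoxybenzene | COc1cc(Br)cc(CCCCCC=C)c1 | intermediate
5 | 3-(hept-6-en-1-yl)-5-methoxyphenylboronic acid | COc1cc(B(O)O)cc(CCCCCC=C)c1 | intermediate
6 | 2,6-dimethoxyphenol | COc1cccc(OC)c1O | starting material
7 | 4-iodo-2,6-dimethoxyphenol | COc1cc(I)cc(OC)c1O | intermediate
8 | diaryl ether with terminal alkene | COc1cc(I)cc(OC)c1Oc1cc(OC)cc(CCCCCC=C)c1 | intermediate
9 | 8-nonen-1-ol | OCCCCCCCC=C | starting material
10 | 8-nonenal | O=CCCCCCCC=C | intermediate
11 | (E)-seco aldehyde/aryl iodide | O=CCCCCCC/C=C/CCCCCc1cc(OC)cc(Oc2c(OC)cc(I)cc2OC)c1 | intermediate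
12 | (R,E)-macrocyclic trimethyl ether | COc1cc2cc(c1)Oc1c(OC)cc(cc1OC)[C@H](O)CCCCCC/C=C/CCCCC2 | intermediate
13 | target | Oc1cc2cc(c1)Oc1c(O)cc(cc1O)[C@H](O)CCCCCC/C=C/CCCCC2 | target

**Total steps:** 9 (Steps 1–9).
**Longest linear sequence:** 7 steps (1 → 2 → 3 → 5 → 7 → 8 → 9).

## Three steps most likely to fail
1. **Step 8 (proposed new step; ee and yield of the macrocyclization).**
   Fallback: run the macro-NHK with achiral Ni/Cr (bipyridine, no chiral ligand) to give racemic 12. Oxidize it with DMP to the macrocyclic ketone, then do Noyori transfer hydrogenation with (R,R)-RuCl(p-cymene)(TsDPEN) and HCO2H/Et3N to set (R). This moves stereocontrol to a separate, known reduction step.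
2. **Step 5 (Chan–Lam coupling with the hindered 2,6-dimethoxyphenol).**
   Fallback: change the order. Ullmann-couple 6 with the ring-A aryl iodide (CuI/picolinic acid, K3PO4, DMSO), then iodinate with NIS as in Step 4.
3. **Step 7 (E/Z ratio and homodimers in cross-metathesis).**
   Fallback: build the E-olefin by Julia–Kocienski olefination instead. Couple a ring-A chain aldehyde with a 1-phenyltetrazolyl sulfone bearing the (CH2)6CHO chain (as a protected aldehyde), then continue to Step 8.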